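At early times I treated each flask as a plain fork, so I followed one molecule of starting material there. I took it that the molecule either meets partner and becomes target, or leaves by a side loss that needs no partner. Partner was charged at 4.00 equiv, so I held it at its charge (pseudo-first-order).

| setting | Wednesday's | Monday's | winter | dusk | autumn | dawn |
|---|---|---|---|---|---|---|
| starting material | 0.070 M | 0.11 M | 0.050 M | 0.050 M | 0.050 M | 0.050 M |
| partner | 4 equiv | 4 equiv | 4.00 equiv | 4.00 equiv | 4.00 equiv | 4.00 equiv |
| temperature | 18 °C | 67 °C | 25 °C | −5 °C | 55 °C | 85 °C |
| remark | run made earlier | run made earlier |  |  |  |  |
| time |  |  | 2.5 h | 2.5 h | 2.5 h | 2.5 h |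

- Wednesday's (time / min: target / %, starting material / %): 20.0: 49, 40; 40.0: 65, 19; 60.0: 68, 8; 80.0: 66, 4; 90.0: 66, 1; 120: 63, 1
- Monday's (time / min: target / %, starting material / %): 1.00: 46, 0; 3.00: 36, 0; 5.00: 22, 0; 8.00: 13, 0; 12.0: 5, 0; 15.0: 2, 2

(standard deviation of a reading: 1.5 percentage points)

* the flask with the highest amount of target, in percent of the starting material charged ("all alike" if they lie within 1.5 percentage points) (winter / dusk / autumn / dawn / all alike)
* final target, as a percentage of the starting material charged, in winter
* final target, as a percentage of the starting material charged, in dusk
* final target, as a percentage of the starting material charged, in autumn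
* final target, as a percentage of the starting material charged, in dawn



Winter looked nearly the same as Wednesday's run, so I started there. At 20.0 min Wednesday's run had made 49 % target from 60.0 % of starting material consumed. Monday's run showed no starting material at its first reading, and its target was falling at 0.202 min⁻¹, so I took that decay back to the start:

Wednesday's share: 81.7 %

Monday's share: 56.3 %

Dividing each share's odds by the partner concentration gave:

Wednesday's: 15.9 M⁻¹

Monday's: 2.93 M⁻¹

Their fall with inverse temperature read as an energy gap, which carried the value to winter's temperature:

gap: 28.5 kJ mol⁻¹

winter: 12.1 M⁻¹

This fork constant, the odds of target against side product per molar of partner, is a selectivity factor. With winter's partner it gave a fork share of 70.7 %.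

So I reckoned winter's fork poorer than Wednesday's, with a lower constant and thinner partner. Target also decays afterwards. Wednesday's run fell 5 percentage points from 60.0 min to 120 min, against a scatter of 1.5 points, and winter ran longer. I therefore expected winter to end below my share.

The forecast, made from the same two runs, named winter, with 41 % in winter, 29 % in dusk, 0.1 % in autumn and 0 % in dawn: “so roughly 41% remains at 2.5 h”. That is a final amount, whereas my 70.7 % is a share at the fork.

The most target stood in winter, 47.3 %, against 29.4 % in dusk, 0.289 % in autumn and 0 % in dawn, with these steps running:

    starting material + partner → target (k = 0.270 M⁻¹ min⁻¹, Ea = 68.0 kJ mol⁻¹)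
    starting material → side product (k = 0.0210 min⁻¹, Ea = 97.0 kJ mol⁻¹)
    partner + target → over-reaction product (k = 0.0180 M⁻¹ min⁻¹, Ea = 67.0 kJ mol⁻¹)
    (constants at 25 °C)

Winter ended 6.3 points above the forecast, and at 2.50 h it held 30.0 % side product and 22.7 % over-reaction product. With partner held at its charge, the fork constant reckoned 29.3 % side product for winter, and with partner held at the 76.8 % of its charge left at the end, 35.0 %. Carried to dawn's temperature, the fork constant became 1.76 M⁻¹. For the dawn flask charged with 16.0 equiv of partner, which ended with 93 % of that charge, this reckoned 41.5 % side product with partner held at its charge. That flask held 41.3 %.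

The numbers in the tables stem from a simulated flask on assumed constants; scatter was added.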